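Retrosynthesis: the phenol O–Si bond is cut last and C-5 of the oxolane is taken back to an ethyl acetal carbon. The ring is then cut at O-1–C-5 and C-3–C-4, together with the C–OH bond of the CH2OH group.
This leaves an (S)-1-arylallyl alcohol (O-1, C-2, C-3 and the CH2OH carbon) and the enol ether ArCH2CH=CHOEt (C-4, C-5).
Enabling feature: O-1–C-2–C-3 with its exocyclic carbon is a masked allylic alcohol and C-4–C-5 a masked enol ether C=C. Once O-1 is acetal-bonded to C-5, a radical at C-4 sits in a 3-oxahex-5-enyl chain and closes the oxolane 5-exo onto C-3.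
Forward: vanillin → silyl ether → vinyl carbinol → lipase resolution; benzyl chloride + ethoxyvinylboronate → enol ether. The two halves are joined and the only ring is closed in one flask, then the acetal is reduced and the phenol freed.
Stereochemistry: C-2 comes from the enzymatic resolution; C-3 and C-4 come from the chair-like transition state of the radical ring closure (2,3-trans, 3,4-cis).

Key step: step 5

Remark: the acetal carbon of 8, 9 and 10 and the iodide carbon of 8 arise as epimer mixtures and are drawn without configuration, because both centres are erased later (radical formation in step 5, reduction in step 6).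

Step 1
Reactants: 1 vanillin
Product: 2 3-methoxy-4-(triisopropylsilyloxy)benzaldehyde
Conditions: TIPSCl, imidazole, DMF, rt
Reagents that add atoms: chlorotri(propan-2-yl)silane (TIPSCl), CC(C)[Si](Cl)(C(C)C)C(C)C
Why: Imidazole-promoted O-silylation of the only hydroxyl group masks the phenol against NIS, the Grignard reagent and the radical step.

Step 2
Reactants: 2 3-methoxy-4-(triisopropylsilyloxy)benzaldehyde
Product: 3 rac-1-[3-methoxy-4-(triisopropylsilyloxy)phenyl]prop-2-en-1-ol
Conditions: CH2=CHMgBr, THF, −78 to 0 °C; then H2O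
Reagents that add atoms: vinylmagnesium bromide, C=C[Mg]Br
Why: Grignard 1,2-addition to the aldehyde should give the racemic vinyl carbinol, the aryl silyl ether being inert to the reagent.

Step 3
Reactants: 3 rac-1-[3-methoxy-4-(triisopropylsilyloxy)phenyl]prop-2-en-1-ol
Product: 4 (S)-1-[3-methoxy-4-(triisopropylsilyloxy)phenyl]prop-2-en-1-ol
Conditions: Novozym 435 (immobilised Candida antarctica lipase B), vinyl acetate, MTBE, 30 °C, stopped just past half conversion; chromatography
Reagents that add atoms: none
Why: Lipase-catalysed kinetic resolution by enantioselective transesterification: by the Kazlauskas rule the (R)-alcohol (aryl large, vinyl medium) is acetylated and the (S)-alcohol is recovered, which fixes C-2 of the target.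

Step 4
Reactants: 5 4-(chloromethyl)-1,2-dimethoxybenzene; 6 2-[(E)-2-ethoxyethenyl]-4,4,5,5-tetramethyl-1,3,2-dioxaborolane
Product: 7 4-[(E)-3-ethoxyprop-2-en-1-yl]-1,2-dimethoxybenzene
Conditions: Pd(PPh3)4 (cat.), K3PO4, dioxane/H2O, 80 °C; purification on Et3N-deactivated silica
Reagents that add atoms: none
Why: Suzuki–Miyaura coupling of a benzylic chloride (oxidative addition to zerovalent palladium) with an alkenylboronate should give the base-stable enol ether with retention of the E geometry.

Step 5
Reactants: 4 (S)-1-[3-methoxy-4-(triisopropylsilyloxy)phenyl]prop-2-en-1-ol; 7 4-[(E)-3-ethoxyprop-2-en-1-yl]-1,2-dimethoxybenzene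
Product: 10 [(2S,3R,4R)-4-(3,4-dimethoxybenzyl)-5-ethoxy-2-[3-methoxy-4-(triisopropylsilyloxy)phenyl]oxolan-3-yl]methanol (C-5 epimers), via iodoacetal 8 (not isolated), via hydroperoxide 9 (not isolated)
Conditions: NIS, CH2Cl2, −40 to 0 °C; then Bu3SnH, air (slow stream), toluene, 0 °C; then PPh3
Reagents that add atoms: N-iodosuccinimide, O=C1CCC(=O)N1I (its iodine is carried only by intermediate 8); dioxygen, O=O
Why: Iodonium transfer from NIS to the enol ether places iodine on the benzyl-bearing carbon and the oxocarbenium ion is captured by the hydroxyl of 4 (O-1–C-5 bond, iodoacetal 8); Bu3Sn• then abstracts iodine, the secondary 3-oxahex-5-enyl radical adds to the internal vinyl carbon (C-3–C-4 bond), the primary radical takes up O2, Bu3SnH reduces the peroxyl radical to hydroperoxide 9 and PPh3 reduces this to the alcohol. The closest known reaction type is the Ueno–Stork haloacetal radical cyclisation in its aerobic, oxygenative variant (tin hydride under air). The oxolane ring is closed by a 5-exo-trig radical cyclisation, the ring oxygen having been tied to C-5 by the acetalisation just before. C-3 is controlled by the C-2 stereocentre, because in the chair-like Beckwith–Houk transition state the aryl group sits pseudo-equatorial and the product should be 2,3-trans; C-4 is controlled by the same transition state, in which a substituent on the radical carbon ends cis to the new exocyclic carbon (3,4-cis); C-2 is not touched and the acetal carbon is left uncontrolled because step 6 erases it. The step needs regioselective iodoalkoxylation (secured by the enol ether oxygen, which makes C-5 the cationic and C-4 the iodinated carbon), 5-exo in place of 6-endo closure (secured by the monosubstituted vinyl group five atoms from the radical) and ring closure before oxygen capture (secured by the fast cyclisation of 3-oxahexenyl radicals and a low stationary O2 concentration).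

Step 6
Reactants: 10 [(2S,3R,4R)-4-(3,4-dimethoxybenzyl)-5-ethoxy-2-[3-methoxy-4-(triisopropylsilyloxy)phenyl]oxolan-3-yl]methanol (C-5 epimers)
Product: 11 [(2S,3R,4R)-4-(3,4-dimethoxybenzyl)-2-[3-methoxy-4-(triisopropylsilyloxy)phenyl]oxolan-3-yl]methanol
Conditions: Et3SiH, BF3·OEt2, CH2Cl2, −78 to −40 °C
Reagents that add atoms: none
Why: Ionic hydrogenation of the lactol ether (loss of ethoxide to the cyclic oxocarbenium ion, hydride transfer from silicon) turns C-5 into CH2, so both acetal epimers should converge on one compound while C-2, C-3 and C-4 stay as set.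

Step 7
Reactants: 11 [(2S,3R,4R)-4-(3,4-dimethoxybenzyl)-2-[3-methoxy-4-(triisopropylsilyloxy)phenyl]oxolan-3-yl]methanol
Product: 12 4'-O-methyllariciresinol, 4-[(2S,3R,4R)-4-(3,4-dimethoxybenzyl)-3-(hydroxymethyl)oxolan-2-yl]-2-methoxyphenol
Conditions: TBAF, AcOH, THF, 0 °C
Reagents that add atoms: none
Why: Fluoride-induced cleavage of the aryl silyl ether, buffered with acetic acid so that no free phenoxide or strong acid meets the benzylic ether, should release the phenol without touching the stereocentres.

Compound list
1 | vanillin (4-hydroxy-3-methoxybenzaldehyde) | COc1cc(C=O)ccc1O | starting material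
2 | 3-methoxy-4-(triisopropylsilyloxy)benzaldehyde | COc1cc(C=O)ccc1O[Si](C(C)C)(C(C)C)C(C)C | intermediate
3 | rac-1-[3-methoxy-4-(triisopropylsilyloxy)phenyl]prop-2-en-1-ol | C=CC(O)c1ccc(O[Si](C(C)C)(C(C)C)C(C)C)c(OC)c1 | intermediate
4 | (S)-1-[3-methoxy-4-(triisopropylsilyloxy)phenyl]prop-2-en-1-ol | C=C[C@H](O)c1ccc(O[Si](C(C)C)(C(C)C)C(C)C)c(OC)c1 | intermediate
5 | 4-(chloromethyl)-1,2-dimethoxybenzene (3,4-dimethoxybenzyl chloride) | COc1ccc(CCl)cc1OC | starting material
6 | 2-[(E)-2-ethoxyethenyl]-4,4,5,5-tetramethyl-1,3,2-dioxaborolane | CCO/C=C/B1OC(C)(C)C(C)(C)O1 | starting material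
7 | 4-[(E)-3-ethoxyprop-2-en-1-yl]-1,2-dimethoxybenzene | CCO/C=C/Cc1ccc(OC)c(OC)c1 | intermediate
8 | iodoacetal: 4-{3-ethoxy-2-iodo-3-[(1S)-1-[3-methoxy-4-(triisopropylsilyloxy)phenyl]prop-2-en-1-yl]oxypropyl}-1,2-dimethoxybenzene, mixture at the acetal and iodide carbons | C=C[C@H](OC(OCC)C(I)Cc1ccc(OC)c(OC)c1)c1ccc(O[Si](C(C)C)(C(C)C)C(C)C)c(OC)c1 | intermediate (not isolated)
9 | hydroperoxide: (2S,3R,4R)-4-(3,4-dimethoxybenzyl)-5-ethoxy-3-(hydroperoxymethyl)-2-[3-methoxy-4-(triisopropylsilyloxy)phenyl]oxolane, C-5 epimers | COc1cc([C@H]2OC(OCC)[C@H](Cc3ccc(OC)c(OC)c3)[C@@H]2COO)ccc1O[Si](C(C)C)(C(C)C)C(C)C | intermediate (not isolated)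
10 | [(2S,3R,4R)-4-(3,4-dimethoxybenzyl)-5-ethoxy-2-[3-methoxy-4-(triisopropylsilyloxy)phenyl]oxolan-3-yl]methanol, C-5 epimers | COc1cc([C@H]2OC(OCC)[C@H](Cc3ccc(OC)c(OC)c3)[C@@H]2CO)ccc1O[Si](C(C)C)(C(C)C)C(C)C | intermediate
11 | [(2S,3R,4R)-4-(3,4-dimethoxybenzyl)-2-[3-methoxy-4-(triisopropylsilyloxy)phenyl]oxolan-3-yl]methanol | COc1cc([C@H]2OC[C@H](Cc3ccc(OC)c(OC)c3)[C@@H]2CO)ccc1O[Si](C(C)C)(C(C)C)C(C)C | intermediate
12 | 4'-O-methyllariciresinol, 4-[(2S,3R,4R)-4-(3,4-dimethoxybenzyl)-3-(hydroxymethyl)oxolan-2-yl]-2-methoxyphenol | COc1cc([C@H]2OC[C@H](Cc3ccc(OC)c(OC)c3)[C@@H]2CO)ccc1O | target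

Total step count: 7. Longest linear sequence: 6 steps (steps 1, 2, 3, 5, 6, 7).

Steps most likely to fail

Step 5. The uncyclised C-4 radical may be captured by oxygen or tin hydride before ring closure, the cis preference at C-3/C-4 in the 5-exo closure may be weak, and the benzylic C-2–H may be autoxidised under air. The fallback moves the radical to C-3 and makes the ether bond in a separate Williamson step. It sets out from 4: hydroxyl-directed epoxidation (VO(acac)2, tBuOOH, CH2Cl2, 0 °C) should give (R)-[3-methoxy-4-(triisopropylsilyloxy)phenyl](oxiran-2-yl)methanol F1, in which the carbinol carbon keeps the spatial arrangement of 4 and either oxirane epimer serves. Commercial (E)-3,4-dimethoxycinnamyl alcohol with PBr3 (Et2O, 0 °C) gives (E)-3,4-dimethoxycinnamyl bromide F2, and F1 with F2 and Ag2O (CH2Cl2, rt) gives the epoxy cinnamyl ether F3. Cp2TiCl (trivalent titanium, made from Cp2TiCl2 and Zn dust, THF, rt) then opens the oxirane to the secondary radical at C-3, which closes 5-exo-trig onto the cinnamyl alkene. A second Cp2TiCl reduces the benzylic radical, and acidic work-up should give 11 directly, so the fallback comes back to the route at 11 and step 6 is not needed.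

Step 6. The Lewis acid may ionise the electron-rich benzylic C-2–O bond (reductive ring opening, epimerisation or Friedel–Crafts capture by the dimethoxyphenyl ring), the free hydroxymethyl group may add to the oxocarbenium ion, or the silyl ether may be lost. The fallback avoids silane and strong Lewis acid and sets out from 10: PPTS in acetone/H2O should hydrolyse the acetal to the lactol F4 (C-5 epimers), and NaBH4 in MeOH should reduce this to the triol F5. Catalytic CSA in CH2Cl2 at 0 °C then ionises the benzylic alcohol, and the cation is captured by the primary hydroxyl of the former acetal carbon (five-membered ring; the other primary hydroxyl would have to form a four-membered ring). This should give the 2,3-trans oxolane 11, where the fallback comes back to the route.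

Step 4. Solvolysis of the electron-rich benzylic chloride in aqueous base and protodeboronation of the alkenylboronate may outrun the cross-coupling, and the enol ether may hydrolyse during isolation. The fallback builds the enol ether by olefination and sets out from commercial methyl eugenol (4-allyl-1,2-dimethoxybenzene): Lemieux–Johnson cleavage (OsO4 cat., NaIO4, 2,6-lutidine, dioxane/H2O) should give (3,4-dimethoxyphenyl)acetaldehyde F6. A Wittig reaction with Ph3P=CHOEt (from (ethoxymethyl)triphenylphosphonium chloride and KOtBu, THF, 0 °C) should give 7 together with its Z isomer F7. The mixture is used as such, because the alkene geometry is lost at the iodoacetal stage, and the fallback comes back to the route at 7.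

Further compounds
F1 | step 5 | (R)-[3-methoxy-4-(triisopropylsilyloxy)phenyl](oxiran-2-yl)methanol, oxirane epimers | C1OC1[C@H](O)c2ccc(O[Si](C(C)C)(C(C)C)C(C)C)c(OC)c2
F2 | step 5 | (E)-3,4-dimethoxycinnamyl bromide, 4-[(E)-3-bromoprop-1-en-1-yl]-1,2-dimethoxybenzene | COc1ccc(/C=C/CBr)cc1OC
F3 | step 5 | 2-{(R)-[(E)-3-(3,4-dimethoxyphenyl)prop-2-en-1-yl]oxy[3-methoxy-4-(triisopropylsilyloxy)phenyl]methyl}oxirane, oxirane epimers | C1OC1[C@H](OC/C=C/c2ccc(OC)c(OC)c2)c3ccc(O[Si](C(C)C)(C(C)C)C(C)C)c(OC)c3
F4 | step 6 | (3R,4R,5S)-3-(3,4-dimethoxybenzyl)-4-(hydroxymethyl)-5-[3-methoxy-4-(triisopropylsilyloxy)phenyl]oxolan-2-ol, C-2 epimers | COc1cc([C@H]2OC(O)[C@H](Cc3ccc(OC)c(OC)c3)[C@@H]2CO)ccc1O[Si](C(C)C)(C(C)C)C(C)C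
F5 | step 6 | (1S,2R,3R)-3-(3,4-dimethoxybenzyl)-2-(hydroxymethyl)-1-[3-methoxy-4-(triisopropylsilyloxy)phenyl]butane-1,4-diol | OC[C@H](Cc1ccc(OC)c(OC)c1)[C@H](CO)[C@H](O)c1ccc(O[Si](C(C)C)(C(C)C)C(C)C)c(OC)c1
F6 | step 4 | (3,4-dimethoxyphenyl)acetaldehyde | COc1ccc(CC=O)cc1OC
F7 | step 4 | 4-[(Z)-3-ethoxyprop-2-en-1-yl]-1,2-dimethoxybenzene | CCO/C=C\Cc1ccc(OC)c(OC)c1
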